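The electrophile in this flask has two takers, nucleophile and protic impurity, and I counted them.

in all of them: nucleophile 0.0105 M

| run | electrophile | free base | protic impurity | remark | time |
|---|---|---|---|---|---|
| Thursday's | 0.0050 M | 0.030 M | 0.20 mM | run made earlier |  |
| Wednesday's | 0.020 M | 0.030 M | 0.20 mM | run made earlier |  |
| flask | 0.010 M | 0.0300 M | 0.200 mM |  | 10 min |

| run | time / min | electrophile / % | target / % |
|---|---|---|---|
| Thursday's | 1.33 | 8.3 | 87.2 |
| Thursday's | 2.50 | 0.8 | 93.6 |
| Thursday's | 4.00 | 0.2 | 94.5 |
| Thursday's | 5.00 | 0 | 95.8 |
| Thursday's | 6.00 | 0.2 | 95.3 |
| Thursday's | 8.00 | 0 | 95.7 |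
| Wednesday's | 0.500 | 58.2 | 42.2 |
| Wednesday's | 1.50 | 48.1 | 51.0 |
| Wednesday's | 3.00 | 45.6 | 52.6 |
| Wednesday's | 4.00 | 46.8 | 51.9 |
| Wednesday's | 6.00 | 45.5 | 52.9 |
| Wednesday's | 8.00 | 46.6 | 51.6 |

(standard deviation of a reading: 0.5 percentage points)

- part of the electrophile that has reacted at 10 min
- share of the unused nucleophile that is free and not bound as protonated nucleophile, at 10 min

- the numbers in the tables scatter with a standard deviation of 0.5 percentage points
- the earlier runs do not show how much of nucleophile is bound; that part of a forecast is a guess

Thursday's run ended with its last target reading 0.215 mM short of the electrophile charged, against 0.20 mM of protic impurity charged, so I let each impurity molecule spend one electrophile. That folded the charges into one number: 1.07 in this flask, the nucleophile plus protic impurity over the electrophile charged. I called it the cover.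

Wednesday's run had a cover of 0.535 and stopped with 53.4% reacted, so nucleophile was its limiting reagent. Thursday's had 2.14 and ended with 0% electrophile. In these two runs the part reacted, as read, therefore stopped at the cover, capped at 100%.

But a cover holds no time, and this flask's surplus was 0.700 mM. That surplus was far less than the electrophile charged, so I expected the tail to crawl. Thursday's first reading, with nucleophile taken by my estimate at an average of 8.00 mM, gave me about 23.4 turnovers for this flask: rate constant times charge times time. Equal partners leave one part in one plus the turnovers, 4.10%, and surplus shortens that. I committed to between 95.9% and the cap, and left the free share unreckoned.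

The forecast gave 98.2% reacted and 80% free, and of the second figure it said “this is a guess”.

The flask gave 97.7% reacted and 62.1% free.

    acid set free + free base ⇌ salt of the base, settled at all times (K = 87100 M⁻¹)
    free base ⇌ dormant form (K = 0.346, k = 0.0699 s⁻¹)
    nucleophile + acid set free ⇌ protonated nucleophile, settled at all times (K = 89000 M⁻¹)
    electrophile + protic impurity → quenched substrate (k = 309 M⁻¹ s⁻¹)
    target → over-reaction product (k = 1.26 × 10⁻⁵ s⁻¹)
    electrophile + nucleophile → acid set free + target (k = 4.76 M⁻¹ s⁻¹)

The 97.7% reacted sits under the cap set by the cover of 1.07, and left until 100 min the same flask reached >99.9% reacted. The neighbour flask charged with 0.0042 M of nucleophile had a cover of 0.440, and at 10 min 44.0% of its electrophile had reacted.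

The readings come from a simulation with constants of no real substance; the scatter is artificial.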